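Germacrane numbering is used (C1 ketone, C3–O–C10 ether bridge, C6/C7 lactone, C8 ester). The route rests on disconnecting C9–C10 of the nine-membered oxacycle (O, C3 to C10). The key step exploits the bridging ether oxygen, which lies next to the C1 ketone and quaternary C10, and the oxygenated C8. Its precursor is an eight-membered cyclic ether (O, C3 to C8 and one CH2) with an exocyclic methylene on C8 and a 2-diazo-3-oxobutyl chain on C3. A copper carbene at C10 is captured by the ring oxygen and the oxonium ylide passes its allyl unit to C10: one step expands the ring, closes the furanone, sets C10 from C3 and leaves a C8 methylene for later oxidation.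

Key step: step 16

Remark: C11 to C13 are the methylene-lactone carbons, C14 is the methyl on C10 and C15 the hydroxymethyl carbon on C4; aldehyde 10 is taken as a purchasable building block.

Step 1
Reactants: 1 (R)-5-(hydroxymethyl)dihydrofuran-2(3H)-one
Product: 2 (R)-5-oxotetrahydrofuran-2-carbaldehyde
Conditions: Dess–Martin periodinane, CH2Cl2, 0 °C to rt
Reagents that add atoms: none
Why: Dess–Martin oxidation gives the aldehyde under neutral conditions, which should leave the adjacent oxygen-bearing stereocentre (future C6) untouched.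

Step 2
Reactants: 2 (R)-5-oxotetrahydrofuran-2-carbaldehyde
Product: 3 (R)-5-vinyldihydrofuran-2(3H)-one
Conditions: Ph3PCH3Br, KN(SiMe3)2, THF, −78 to 0 °C
Reagents that add atoms: methyltriphenylphosphonium bromide, C[P+](c1ccccc1)(c1ccccc1)c1ccccc1.[Br-]
Why: Wittig methylenation with the salt-free ylide at low temperature should be faster than epimerisation of the α-oxygenated aldehyde or attack on the lactone.

Step 3
Reactants: 3 (R)-5-vinyldihydrofuran-2(3H)-one
Product: 6 (R)-4-(tert-butyldimethylsilyloxy)hex-5-enoic acid, via potassium (R)-4-hydroxyhex-5-enoate 4 (not isolated), via silyl ester silyl ether 5 (not isolated)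
Conditions: KOH, MeOH/H2O, rt; TBSCl, imidazole, DMF; K2CO3 (cat.), MeOH/THF/H2O; then pH 4
Reagents that add atoms: potassium hydroxide, [K+].[OH-]; tert-butyldimethylsilyl chloride, CC(C)(C)[Si](C)(C)Cl
Why: Saponification opens the lactone, silylation caps both oxygens and mild methanolysis of the labile silyl ester returns the acid, with no bond to the stereocentre broken.

Step 4
Reactants: 6 (R)-4-(tert-butyldimethylsilyloxy)hex-5-enoic acid; 7 (R)-4-benzyloxazolidin-2-one
Product: 9 (R)-4-benzyl-3-[(R)-4-(tert-butyldimethylsilyloxy)hex-5-enoyl]oxazolidin-2-one, via mixed pivalic anhydride 8 (not isolated)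
Conditions: t-BuCOCl, Et3N, THF, −20 °C; then 7, LiCl, rt
Reagents that add atoms: none
Why: N-acylation of the oxazolidinone through the mixed pivalic anhydride with LiCl assistance is the standard way to attach the Evans auxiliary.

Step 5
Reactants: 9 (R)-4-benzyl-3-[(R)-4-(tert-butyldimethylsilyloxy)hex-5-enoyl]oxazolidin-2-one; 10 3-(4-methoxybenzyloxy)propanal
Product: 12 syn-aldol imide (R)-4-benzyl-3-{(2R,4R)-4-(tert-butyldimethylsilyloxy)-2-[(1S)-1-hydroxy-3-(4-methoxybenzyloxy)propyl]hex-5-enoyl}oxazolidin-2-one, via Z boron enolate 11 (not isolated)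
Conditions: Bu2BOTf, i-Pr2NEt, CH2Cl2, −78 to 0 °C; then 10, −78 to 0 °C; H2O2, MeOH, pH 7 buffer
Reagents that add atoms: none
Why: In this Evans syn aldol the Z boron enolate reacts through a chair Zimmerman–Traxler transition state on the face away from the benzyl group, so the auxiliary sets C4 and the C3 carbinol (3S, syn) regardless of the remote C6 centre.

Step 6
Reactants: 12 syn-aldol imide
Product: 13 (3S,4S,6R)-6-(tert-butyldimethylsilyloxy)-4-(hydroxymethyl)-1-(4-methoxybenzyloxy)oct-7-en-3-ol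
Conditions: LiBH4, H2O (1 equiv), Et2O, 0 °C
Reagents that add atoms: none
Why: Reductive cleavage of the imide with LiBH4 should release the primary C15 alcohol and the auxiliary without touching the ethers.

Step 7
Reactants: 13 diol
Product: 14 (3S,4S,6R)-6-(tert-butyldimethylsilyloxy)-4-[(tert-butyldiphenylsilyloxy)methyl]-1-(4-methoxybenzyloxy)oct-7-en-3-ol
Conditions: TBDPSCl, imidazole, CH2Cl2, 0 °C
Reagents that add atoms: tert-butyldiphenylsilyl chloride, CC(C)(C)[Si](Cl)(c1ccccc1)c1ccccc1
Why: Silylation with the bulky chlorosilane is selective for the primary hydroxyl of the 1,3-diol.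

Step 8
Reactants: 14 secondary alcohol; 15 3-chloro-2-(chloromethyl)prop-1-ene
Product: 16 3-O-[2-(chloromethyl)allyl] ether of 14
Conditions: NaH, 15 (5 equiv), Bu4NI (cat.), THF/DMF, 0 °C to rt
Reagents that add atoms: none
Why: Williamson etherification of the C3 alkoxide with an excess of the symmetrical allylic dichloride should give the mono-ether, and iodide catalysis keeps the temperature low enough to avoid silyl migration.

Step 9
Reactants: 16 diene ether
Product: 17 (3S,4S,6R)-oxocene chloride: ring O–C3–C4–C5–C6–C7=C8–CH2; C3 2-(4-methoxybenzyloxy)ethyl; C4 CH2OTBDPS; C6 OTBS; C8 CH2Cl (C9)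
Conditions: RuCl2(=CHPh)(PCy3)(H2IMes) (second-generation Grubbs catalyst, 10 mol %), toluene (2 mM), 80 °C
Reagents that add atoms: none
Why: Ring-closing metathesis between the vinyl group and the 1,1-disubstituted allyl ether should close the eight-membered ring as the ring-cis trisubstituted alkene, driven by loss of ethene at high dilution.

Step 10
Reactants: 17 oxocene chloride
Product: 19 (3S,4S,6R)-oxocene allylic alcohol (C9–OH; otherwise as 17), via allylic acetate 18 (not isolated)
Conditions: KOAc, DMF, 50 °C; then K2CO3 (cat.), MeOH, rt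
Reagents that add atoms: potassium acetate, [K+].CC(=O)[O-]
Why: SN2 displacement of the primary allylic chloride by acetate followed by methanolysis gives the allylic alcohol without allylic transposition.

Step 11
Reactants: 19 oxocene allylic alcohol; 20 triethyl orthoacetate
Product: 22 (3S,4S,6R,7R)-lactone: eight-membered ether O–C3–C4–C5–C6–C7–C8(=C9H2)–CH2 carrying a trans-fused γ-lactone O6–C12(=O)–C11H2–C7; C3 2-(4-methoxybenzyloxy)ethyl; C4 CH2OTBDPS, via Claisen ethyl ester 21 (not isolated)
Conditions: 20 (10 equiv), EtCO2H (cat.), 140 °C; then camphorsulfonic acid, MeOH, 40 °C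
Reagents that add atoms: none
Why: The Johnson–Claisen rearrangement passes through a chair transition state that delivers the C11–C12 unit to C7 on the face anti to the bulky C6 silyloxy group and moves the alkene to the exocyclic C8=C9 position; acid then removes the secondary TBS ether and closes the trans-fused γ-lactone.

Step 12
Reactants: 22 lactone
Product: 24 (3S,4S,6R,7R,11R)-11-(acetoxymethyl) lactone, via hydroxymethyl lactone 23 (not isolated)
Conditions: LiN(i-Pr)2, THF, −78 °C; CH2O (gas, from paraformaldehyde); then Ac2O, −78 to 0 °C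
Reagents that add atoms: formaldehyde, C=O; acetic anhydride, CC(=O)OC(C)=O
Why: Aldol reaction of the lactone lithium enolate with monomeric formaldehyde (anti to the C7 substituent) followed by acetylation installs a latent α-methylene group whose C11 centre is removed later.

Step 13
Reactants: 24 acetoxymethyl lactone
Product: 25 primary alcohol at C1 (side chain on C3 is CH2CH2OH)
Conditions: DDQ, CH2Cl2/pH 7 buffer, 0 °C
Reagents that add atoms: none
Why: Oxidative cleavage of the 4-methoxybenzyl ether with DDQ is selective in the presence of the silyl ether, esters and the isolated alkene.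

Step 14
Reactants: 25 primary alcohol
Product: 26 C1 carboxylic acid (side chain on C3 is CH2CO2H)
Conditions: TEMPO (cat.), PhI(OAc)2, MeCN/H2O, rt
Reagents that add atoms: water, O
Why: The oxoammonium oxidation takes the primary alcohol through the aldehyde hydrate to the acid without affecting the alkene.

Step 15
Reactants: 26 carboxylic acid
Product: 28 α-diazoketone (side chain on C3 is CH2–C(=O)–C(=N2)–CH3; the diazo carbon is C10), via mixed carbonic anhydride 27 (not isolated)
Conditions: i-BuOCOCl, N-methylmorpholine, THF, −20 °C; then CH3CHN2, Et2O, −20 to 0 °C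
Reagents that add atoms: diazoethane, CC=[N+]=[N-]
Why: Acylation of diazoethane by the mixed anhydride (Arndt–Eistert-type diazoketone synthesis) gives the methyl-substituted diazoketone, and the unactivated alkene does not undergo dipolar cycloaddition.

Step 16
Reactants: 28 α-diazoketone
Product: 30 (3S,4S,6R,7R,10S,11R)-ring-expanded dihydrofuranone: C3–O–C10 bridge; C1 ketone; C14 methyl on C10; C8=CH2; nine-membered ring O–C3 to C10, via oxonium ylide 29 (not isolated)
Conditions: Cu(CF3COCHCOCF3)2 (5 mol %), CH2Cl2, reflux, slow addition of 28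
Reagents that add atoms: none
Why: The copper carbene formed from 28 at C10 is attacked by a lone pair of the ring ether oxygen to give the bicyclic oxonium ylide 29, whose allyl group then moves from oxygen to C10 by a [2,3]-sigmatropic shift (the alternative [1,2]-Stevens shift gives the same product, because both ends of the 2-substituted allyl unit are CH2). This is oxonium ylide formation and rearrangement of a cyclic allylic ether carrying a tethered α-diazoketone, the known route to oxygen-bridged medium rings. The furanone ring (O, C3, C2, C1, C10) closes by five-membered cyclisation of oxygen onto the carbene carbon, and the nine-membered ring (O, C3 to C10) arises from the eight-membered ether through the five-centre cyclic transition state of the shift, in which the O–CH2 bond breaks and the C9–C10 bond forms. The quaternary centre C10 is controlled by C3: only the cis-fused ylide can pass the allyl group on, so C9 ends up cis to C4 across the new five-membered ring (3S gives 10S). The step needs ylide formation to outrun C–H insertion and hydride migration in the carbene, which the five-membered reach of the ether oxygen and the electron-poor copper catalyst should secure.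

Step 17
Reactants: 30 dihydrofuranone
Product: 32 (4S,6R,7R,10S,11R)-3(2H)-furanone (C2=C3 double bond), via silyl enol ether 31 (not isolated)
Conditions: Me3SiOTf, Et3N, CH2Cl2, −78 to 0 °C; then Pd(OAc)2, MeCN, rt
Reagents that add atoms: none
Why: In this Saegusa–Ito oxidation soft enolisation can only go toward C2 because C10 is quaternary, and Pd(OAc)2 dehydrogenates the silyl enol ether to the furanone, which erases the relay centre C3.

Step 18
Reactants: 32 furanone
Product: 34 C8 ketone, via vicinal diol 33 (not isolated)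
Conditions: OsO4 (cat.), NaIO4, 2,6-lutidine, dioxane/H2O, rt
Reagents that add atoms: osmium tetroxide, O=[Os](=O)(=O)=O; sodium periodate, [Na+].[O-]I(=O)(=O)=O
Why: In this Lemieux–Johnson cleavage OsO4 should dihydroxylate the electron-rich 1,1-disubstituted alkene in preference to the push–pull furanone alkene, and periodate cleaves the diol to the ketone.

Step 19
Reactants: 34 C8 ketone
Product: 35 (8R)-alcohol
Conditions: NaBH4, CeCl3·7H2O, MeOH, −78 °C
Reagents that add atoms: none
Why: Luche reduction at low temperature should reduce the ketone and not the vinylogous-ester carbonyl, with hydride adding in the Felkin–Anh sense relative to C7 (anti to the C7–C6 bond, past H-7) so that the hydroxyl ends up cis to C11 (8R).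

Step 20
Reactants: 35 (8R)-alcohol; 36 angelic acid
Product: 37 8-O-angelate
Conditions: 36, 2,4,6-trichlorobenzoyl chloride, Et3N, toluene, rt; then 35, 80 °C
Reagents that add atoms: none
Why: Yamaguchi-type esterification through the mixed 2,4,6-trichlorobenzoic anhydride, run without a nucleophilic amine catalyst, should acylate the hindered alcohol without isomerising the Z double bond to the tiglate.

Step 21
Reactants: 37 8-O-angelate
Product: 38 15-O-TBDPS ether of the target (α-methylene lactone)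
Conditions: DBU (1.1 equiv), CH2Cl2, 0 °C
Reagents that add atoms: none
Why: E1cB elimination of acetate from the β-acetoxy lactone unveils the α-methylene-γ-butyrolactone and removes the temporary C11 centre.

Step 22
Reactants: 38 silyl ether
Product: 39 target CNP0108636.1
Conditions: HF·pyridine, pyridine/THF, 0 °C to rt
Reagents that add atoms: none
Why: Fluoride-mediated desilylation under buffered, mildly acidic conditions should free the C15 alcohol without harming the Michael acceptor, the furanone or the angelate.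

Compound list
1 | (R)-5-(hydroxymethyl)dihydrofuran-2(3H)-one | O=C1CC[C@H](CO)O1 | starting material
2 | (R)-5-oxotetrahydrofuran-2-carbaldehyde | O=C[C@H]1CCC(=O)O1 | intermediate
3 | (R)-5-vinyldihydrofuran-2(3H)-one | C=C[C@H]1CCC(=O)O1 | intermediate
4 | potassium (R)-4-hydroxyhex-5-enoate | C=C[C@H](O)CCC(=O)[O-].[K+] | intermediate
5 | tert-butyldimethylsilyl (R)-4-(tert-butyldimethylsilyloxy)hex-5-enoate | C=C[C@H](O[Si](C)(C)C(C)(C)C)CCC(=O)O[Si](C)(C)C(C)(C)C | intermediate
6 | (R)-4-(tert-butyldimethylsilyloxy)hex-5-enoic acid | C=C[C@H](O[Si](C)(C)C(C)(C)C)CCC(=O)O | intermediate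
7 | (R)-4-benzyloxazolidin-2-one | O=C1N[C@H](Cc2ccccc2)CO1 | starting material
8 | mixed pivalic anhydride of 6 | C=C[C@H](O[Si](C)(C)C(C)(C)C)CCC(=O)OC(=O)C(C)(C)C | intermediate
9 | (R)-4-benzyl-3-[(R)-4-(tert-butyldimethylsilyloxy)hex-5-enoyl]oxazolidin-2-one | C=C[C@H](O[Si](C)(C)C(C)(C)C)CCC(=O)N1C(=O)OC[C@H]1Cc1ccccc1 | intermediate
10 | 3-(4-methoxybenzyloxy)propanal | O=CCCOCc1ccc(OC)cc1 | starting material
11 | Z dibutylboron enolate of 9 | CCCCB(CCCC)O/C(=C\C[C@@H](O[Si](C)(C)C(C)(C)C)C=C)N1C(=O)OC[C@H]1Cc1ccccc1 | intermediate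
12 | syn-aldol imide (2R,4R,1'S in the acyl chain; C3 S, C6 R in germacrane numbering) | C=C[C@H](O[Si](C)(C)C(C)(C)C)C[C@@H](C(=O)N1C(=O)OC[C@H]1Cc1ccccc1)[C@@H](O)CCOCc1ccc(OC)cc1 | intermediate
13 | (3S,4S,6R)-6-(tert-butyldimethylsilyloxy)-4-(hydroxymethyl)-1-(4-methoxybenzyloxy)oct-7-en-3-ol | C=C[C@H](O[Si](C)(C)C(C)(C)C)C[C@@H](CO)[C@@H](O)CCOCc1ccc(OC)cc1 | intermediate
14 | (3S,4S,6R)-6-(tert-butyldimethylsilyloxy)-4-[(tert-butyldiphenylsilyloxy)methyl]-1-(4-methoxybenzyloxy)oct-7-en-3-ol | C=C[C@H](O[Si](C)(C)C(C)(C)C)C[C@@H](CO[Si](c1ccccc1)(c1ccccc1)C(C)(C)C)[C@@H](O)CCOCc1ccc(OC)cc1 | intermediate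
15 | 3-chloro-2-(chloromethyl)prop-1-ene | C=C(CCl)CCl | starting material
16 | 3-O-[2-(chloromethyl)allyl] ether of 14 | C=C[C@H](O[Si](C)(C)C(C)(C)C)C[C@@H](CO[Si](c1ccccc1)(c1ccccc1)C(C)(C)C)[C@@H](OCC(=C)CCl)CCOCc1ccc(OC)cc1 | intermediate
17 | (3S,4S,6R)-oxocene chloride (ring-cis C7=C8; C8–CH2Cl) | ClC/C1=C/[C@H](O[Si](C)(C)C(C)(C)C)C[C@@H](CO[Si](c2ccccc2)(c2ccccc2)C(C)(C)C)[C@H](CCOCc2ccc(OC)cc2)OC1 | intermediate
18 | oxocene allylic acetate | CC(=O)OC/C1=C/[C@H](O[Si](C)(C)C(C)(C)C)C[C@@H](CO[Si](c2ccccc2)(c2ccccc2)C(C)(C)C)[C@H](CCOCc2ccc(OC)cc2)OC1 | intermediate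
19 | (3S,4S,6R)-oxocene allylic alcohol | OC/C1=C/[C@H](O[Si](C)(C)C(C)(C)C)C[C@@H](CO[Si](c2ccccc2)(c2ccccc2)C(C)(C)C)[C@H](CCOCc2ccc(OC)cc2)OC1 | intermediate
20 | triethyl orthoacetate | CCOC(C)(OCC)OCC | starting material
21 | (3S,4S,6R,7R)-ethyl ester from the Claisen rearrangement (C7–CH2CO2Et; C8=C9H2 exocyclic; C6–OTBS) | C=C1[C@@H](CC(=O)OCC)[C@H](O[Si](C)(C)C(C)(C)C)C[C@@H](CO[Si](c2ccccc2)(c2ccccc2)C(C)(C)C)[C@H](CCOCc2ccc(OC)cc2)OC1 | intermediate
22 | (3S,4S,6R,7R)-trans-fused γ-lactone on the 8-methylene eight-membered ether | O=C1O[C@@H]2C[C@@H](CO[Si](c3ccccc3)(c3ccccc3)C(C)(C)C)[C@H](CCOCc3ccc(OC)cc3)OCC(=C)[C@H]2C1 | intermediate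
23 | 11-(hydroxymethyl) lactone (as its lithium alkoxide in the flask) | O=C1O[C@@H]2C[C@@H](CO[Si](c3ccccc3)(c3ccccc3)C(C)(C)C)[C@H](CCOCc3ccc(OC)cc3)OCC(=C)[C@H]2[C@@H]1CO | intermediate
24 | (3S,4S,6R,7R,11R)-11-(acetoxymethyl) lactone | O=C1O[C@@H]2C[C@@H](CO[Si](c3ccccc3)(c3ccccc3)C(C)(C)C)[C@H](CCOCc3ccc(OC)cc3)OCC(=C)[C@H]2[C@@H]1COC(C)=O | intermediate
25 | C1 primary alcohol | O=C1O[C@@H]2C[C@@H](CO[Si](c3ccccc3)(c3ccccc3)C(C)(C)C)[C@H](CCO)OCC(=C)[C@H]2[C@@H]1COC(C)=O | intermediate
26 | C1 carboxylic acid | O=C1O[C@@H]2C[C@@H](CO[Si](c3ccccc3)(c3ccccc3)C(C)(C)C)[C@H](CC(=O)O)OCC(=C)[C@H]2[C@@H]1COC(C)=O | intermediate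
27 | mixed isobutyl carbonic anhydride of 26 | O=C1O[C@@H]2C[C@@H](CO[Si](c3ccccc3)(c3ccccc3)C(C)(C)C)[C@H](CC(=O)OC(=O)OCC(C)C)OCC(=C)[C@H]2[C@@H]1COC(C)=O | intermediate
28 | α-diazoketone (2-diazo-3-oxobutyl chain on C3 of the eight-membered ether) | O=C1O[C@@H]2C[C@@H](CO[Si](c3ccccc3)(c3ccccc3)C(C)(C)C)[C@H](CC(=O)C(C)=[N+]=[N-])OCC(=C)[C@H]2[C@@H]1COC(C)=O | intermediate
29 | bicyclic oxonium ylide (O bonded to C3, OCH2 and C10) | O=C1O[C@@H]2C[C@@H](CO[Si](c4ccccc4)(c4ccccc4)C(C)(C)C)[C@@H]3CC(=O)[C-](C)[O+]3CC(=C)[C@H]2[C@@H]1COC(C)=O | intermediate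
30 | (3S,4S,6R,7R,10S,11R)-ring-expanded dihydrofuranone with C8=CH2 | O=C1O[C@@H]2C[C@@H](CO[Si](c4ccccc4)(c4ccccc4)C(C)(C)C)[C@@H]3CC(=O)[C@](C)(CC(=C)[C@H]2[C@@H]1COC(C)=O)O3 | intermediate
31 | trimethylsilyl enol ether of 30 (C1=C2) | O=C1O[C@@H]2C[C@@H](CO[Si](c4ccccc4)(c4ccccc4)C(C)(C)C)[C@@H]3C=C(O[Si](C)(C)C)[C@](C)(CC(=C)[C@H]2[C@@H]1COC(C)=O)O3 | intermediate
32 | (4S,6R,7R,10S,11R)-3(2H)-furanone with C8=CH2 | O=C1O[C@@H]2C[C@@H](CO[Si](c4ccccc4)(c4ccccc4)C(C)(C)C)C3=CC(=O)[C@](C)(CC(=C)[C@H]2[C@@H]1COC(C)=O)O3 | intermediate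
33 | C8 vicinal diol (configuration at C8 of no consequence) | O=C1O[C@@H]2C[C@@H](CO[Si](c4ccccc4)(c4ccccc4)C(C)(C)C)C3=CC(=O)[C@](C)(C[C@](O)(CO)[C@H]2[C@@H]1COC(C)=O)O3 | intermediate
34 | C8 ketone | O=C1O[C@@H]2C[C@@H](CO[Si](c4ccccc4)(c4ccccc4)C(C)(C)C)C3=CC(=O)[C@](C)(CC(=O)[C@H]2[C@@H]1COC(C)=O)O3 | intermediate
35 | (8R)-alcohol | O=C1O[C@@H]2C[C@@H](CO[Si](c4ccccc4)(c4ccccc4)C(C)(C)C)C3=CC(=O)[C@](C)(C[C@@H](O)[C@H]2[C@@H]1COC(C)=O)O3 | intermediate
36 | angelic acid, (Z)-2-methylbut-2-enoic acid | C/C=C(/C)C(=O)O | starting material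
37 | 8-O-angelate with 11-(acetoxymethyl) lactone | O=C1O[C@@H]2C[C@@H](CO[Si](c4ccccc4)(c4ccccc4)C(C)(C)C)C3=CC(=O)[C@](C)(C[C@@H](OC(=O)/C(C)=C\C)[C@H]2[C@@H]1COC(C)=O)O3 | intermediate
38 | 15-O-(tert-butyldiphenylsilyl) ether of the target | C=C1C(=O)O[C@@H]2C[C@@H](CO[Si](c4ccccc4)(c4ccccc4)C(C)(C)C)C3=CC(=O)[C@](C)(C[C@@H](OC(=O)/C(C)=C\C)[C@@H]12)O3 | intermediate
39 | CNP0108636.1 | C=C1C(=O)O[C@@H]2C[C@@H](CO)C3=CC(=O)[C@](C)(C[C@@H](OC(=O)/C(C)=C\C)[C@@H]12)O3 | target

Total step count: 22. Longest linear sequence: 22 steps (1 to 39).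

Steps most likely to fail

Step 16. Hydride migration within the methyl-bearing copper carbene, or C–H insertion, may outrun capture by the ring oxygen. The fallback sets out from acid 26 and comes back at 30; it replaces the carbene by a two-acceptor one without a migratable hydrogen and introduces the methyl afterwards. Acid 26 is activated with 1,1'-carbonyldiimidazole and condensed with PhSO2CH2Li (THF, −78 °C) to the β-keto sulfone F1. Diazo transfer with 4-acetamidobenzenesulfonyl azide and Et3N in MeCN gives the α-diazo-β-keto sulfone F2. Rh2(OAc)4 in CH2Cl2 should then bring about the same oxonium ylide formation and allyl shift, giving the ring-expanded C10 phenylsulfonyl ketone F3. Reductive desulfonylation of F3 with SmI2 (THF/HMPA, −78 °C) generates the C10 enolate regiospecifically; MeI can reach it only from the face outside the bridge and delivers 30.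

Step 9. Oligomerisation by cross-metathesis and slow engagement of the 1,1-disubstituted alkene may prevail over closure of the strained eight-membered trisubstituted alkene. The fallback sets out from alcohol 14 and comes back at allylic alcohol 19; the ring is closed by an intramolecular Horner–Wadsworth–Emmons reaction instead. Oxa-Michael addition of the alkoxide of 14 (KN(SiMe3)2 cat., THF, −78 °C) to ethyl 2-(diethoxyphosphoryl)acrylate gives the phosphonate ether F4 (mixture at the phosphonate carbon). OsO4/NaIO4 cleavage of its vinyl group gives the aldehyde F5. LiCl and i-Pr2NEt in MeCN at high dilution close the ring to the ring-cis enoate F6, and i-Bu2AlH (CH2Cl2, −78 °C) reduces F6 to 19.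

Step 19. Facial selectivity of hydride delivery to the C8 ketone in the bridged ten-membered ring may be poor or reversed. The fallback sets out from ketone 34 and comes back at angelate 37. If reduction gives mainly the C8 epimer, the (8S)-alcohol F7, it is esterified with inversion by a Mitsunobu reaction with angelic acid 36 (PPh3, diisopropyl azodicarboxylate, toluene, 0 °C), which gives 37 directly and replaces step 20.

Further compounds
F1 | step 16 | β-keto sulfone (side chain on C3 is CH2–C(=O)–CH2SO2Ph) | O=C1O[C@@H]2C[C@@H](CO[Si](c3ccccc3)(c3ccccc3)C(C)(C)C)[C@H](CC(=O)CS(=O)(=O)c3ccccc3)OCC(=C)[C@H]2[C@@H]1COC(C)=O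
F2 | step 16 | α-diazo-β-keto sulfone | O=C1O[C@@H]2C[C@@H](CO[Si](c3ccccc3)(c3ccccc3)C(C)(C)C)[C@H](CC(=O)C(=[N+]=[N-])S(=O)(=O)c3ccccc3)OCC(=C)[C@H]2[C@@H]1COC(C)=O
F3 | step 16 | ring-expanded dihydrofuranone with phenylsulfonyl on C10 | O=C1O[C@@H]2C[C@@H](CO[Si](c4ccccc4)(c4ccccc4)C(C)(C)C)[C@@H]3CC(=O)[C@](S(=O)(=O)c4ccccc4)(CC(=C)[C@H]2[C@@H]1COC(C)=O)O3
F4 | step 9 | phosphonate ether of 14 (mixture at the phosphonate carbon) | C=C[C@H](O[Si](C)(C)C(C)(C)C)C[C@@H](CO[Si](c1ccccc1)(c1ccccc1)C(C)(C)C)[C@@H](OCC(C(=O)OCC)P(=O)(OCC)OCC)CCOCc1ccc(OC)cc1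
F5 | step 9 | C7 aldehyde phosphonate | O=C[C@H](O[Si](C)(C)C(C)(C)C)C[C@@H](CO[Si](c1ccccc1)(c1ccccc1)C(C)(C)C)[C@@H](OCC(C(=O)OCC)P(=O)(OCC)OCC)CCOCc1ccc(OC)cc1
F6 | step 9 | oxocene ethyl enoate (ester carbon is C9) | CCOC(=O)/C1=C/[C@H](O[Si](C)(C)C(C)(C)C)C[C@@H](CO[Si](c2ccccc2)(c2ccccc2)C(C)(C)C)[C@H](CCOCc2ccc(OC)cc2)OC1
F7 | step 19 | (8S)-alcohol, C8 epimer of 35 | O=C1O[C@@H]2C[C@@H](CO[Si](c4ccccc4)(c4ccccc4)C(C)(C)C)C3=CC(=O)[C@](C)(C[C@H](O)[C@H]2[C@@H]1COC(C)=O)O3
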